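## Structural features

Selaginellin F is built on a central benzene ring A that carries four contiguous carbon substituents: the triarylmethylidene carbon on C1, a 2,4-dihydroxyphenyl ring (ring C) on C2, a hydroxymethyl group on C5 and a (4-hydroxyphenyl)ethynyl unit (ring E at the alkyne terminus) on C6, with C3 and C4 left as CH. The methylidene carbon is doubly bonded to a cyclohexa-2,5-dienone (ring B) and singly bonded to a 4-hydroxyphenyl ring (ring D), so rings B and D are the two faces of one bis(4-hydroxyphenyl)carbinol and can both come from one aryl nucleophile used twice. There is no stereocentre, and because ring B is symmetric the exocyclic double bond has no E/Z descriptor, so the problem is one of regiochemistry and functional-group tolerance. Four elements are fragile: the electrophilic quinone methide, to which the C2' hydroxyl of ring C could add and so close a 6H-benzo[c]chromene, the diarylalkyne flanked by a benzylic alcohol and the carbinol carbon, which is open to hydroalkoxylation, the ionisable benzylic alcohol, and the oxidisable phenols. The real difficulty is the crowding at C1, C2 and C6 of ring A, where a fully substituted triaryl carbon must be assembled between a biaryl bond and an alkyne, together with a final unmasking of every phenol without harsh ether cleavage. The key step uses the 1,2-relationship of C1 and C2 on ring A and the ortho hydroxyl of ring C. A carboxyl carbon on C1 guides copper to a C2–Br bond, free resorcinol is arylated at its C4, and the C2' hydroxyl then lactonises onto the C1 carboxyl, so the biaryl bond and a masked double electrophile at the future methylidene carbon arise together.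

## Logic of the disconnections

18 is traced to 16 (through 17) by cutting five O–Si bonds and by adding water across the exocyclic double bond. The quinone methide is the dehydrated form of a bis(4-hydroxyphenyl)carbinol, so the sensitive chromophore is made last. Masking every oxygen as a silyl ether means one fluoride treatment can replace any aryl methyl ether cleavage. The forward step must remove five silyl groups and dehydrate without touching the alkyne and without letting the ring C hydroxyl close onto the cationic carbon.

16 is cut at both bonds from the carbinol carbon to rings B and D, giving 12 and two equivalents of 14 (from 13) by way of 15. Because rings B and D are identical at the carbinol stage, a lactone carbonyl on C1 serves as a double electrophile, and its opening releases the ring C hydroxyl. The gain is large: a triaryl carbon becomes a carbonyl group. The demand is a second addition to a ketone flanked by the biaryl and the alkyne.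

12 is cut at the C6–C(sp) bond to give 10 and 11. The alkyne is introduced late because it would not survive the copper chemistry of the key step. The peri position next to the lactone carbonyl is activated for oxidative addition. The demand is a cross-coupling at a carbon with two ortho neighbours.

10 is taken back through 9 and 8 to 7 and then to 6 by functional-group changes only: sulfonate from the phenol, phenol from the methyl ether, silyl ethers from the two free hydroxyls. The methyl ether at C6 of ring A is the one oxygen that a chelating Lewis acid can pick out, because it sits peri to the lactone carbonyl. The demand is that this cleavage spares the benzylic silyl ether beside it.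

6 is cut at the biaryl bond between C2 of ring A and C4 of 4, and at the lactone C–O bond, leading through 5 to 3 and 4. This is the strategic cut. It removes a ring and the only biaryl bond, and returns an unfunctionalised diphenol and a simple bromo acid. The demand is C-arylation at the right carbon of 4, in water, on a carboxylate with substituents on both flanks.

3 is cut at the bond between C1 of ring A and the carboxyl carbon, giving 1 by way of 2. The ring hydrogen between the methoxy group and the bromine is the most acidic one, so a one-carbon electrophile can be placed there directly. The demand is a clean second deprotonation of the alkoxide of 1 at low temperature.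

## Other disconnections considered

Alternative 1: The cut runs through ring A itself (bonds C1–C6, C2–C3 and C4–C5). Ring A would be assembled from the ester-tethered 1,6-diyne 4-[(tert-butyldimethylsilyl)oxy]but-2-yn-1-yl 3-(2,4-dimethoxyphenyl)prop-2-ynoate (A1) and acetylene (A2), and the cyclotrimerisation would deliver the phthalide 7-(2,4-dimethoxyphenyl)-4-[(tert-butyldimethylsilyloxy)methyl]isobenzofuran-1(3H)-one (A3).
- Forward reaction: RhCl(PPh3)3 would couple the two tethered alkynes of A1 on rhodium to a five-membered metallacycle, insert A2 and release A3, closing ring A fused to a five-membered lactone.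
- In its favour: all four contiguous substituents of ring A are placed by construction, since the tether of A1 fixes the C1/C6 pair and the symmetric alkyne A2 fills C3/C4. The conditions are neutral and catalytic.
- Where it is better: regiochemical certainty of the ring A pattern. In the chosen route that pattern rests on the selectivity of the lithiation in step 1.
- Against it here: A3 delivers C6 as a lactone CH2–O carbon, not as an alkyne. The lactone would have to be opened, the benzylic carbon oxidised to the aldehyde, homologated to a terminal alkyne and arylated, all beside a second benzylic oxygen that must stay distinct. The C1 carboxyl would no longer sit in a biaryl lactone, and double aryl addition to a phthalide-type carbonyl tends to stop at a cyclic ether. Ring C arrives in A3 as a dimethyl ether whose late cleavage would need a strong Lewis acid in the presence of the alkyne and the benzylic alcohol.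
- Mechanism: the cyclotrimerisation must compete with self-trimerisation of A1 under an atmosphere of A2; the copper arylation of step 2 competes mainly with loss of bromine.
- Step economy: the road to A1 would need roughly three to four steps against one step to 3, and roughly eight to nine operations would follow A3 against six after 6. The chosen plan is shorter overall.

Alternative 2: Two exocyclic bonds of ring A are cut at once, C6–C(sp) and C1–CO2H. This leads back to the aryne precursor 3-methoxy-6-[(pivaloyloxy)methyl]-2-(trimethylsilyl)phenyl trifluoromethanesulfonate (A4), 4-ethynylanisole (A5) and carbon dioxide (A6), which the key step would join to 6-methoxy-2-[(4-methoxyphenyl)ethynyl]-3-(pivaloyloxymethyl)benzoic acid (A7).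
- Forward reaction: CsF would release the aryne from A4. The alkynylcopper (ArC≡CCu) formed from A5 and CuI would add to the aryne carbon remote from the methoxy group, and the aryl–copper bond then formed next to the methoxy group would be carboxylated by A6 to give A7. No ring is closed.
- In its favour, and where it is better: alkyne and carboxyl enter in one operation, and in A7 the alkyne already sits on C6 without a crowded cross-coupling. The chosen route spends steps 1 and 4 to 6 on these two substituents.
- Against it here: the site of attack on the aryne rests on the inductive pull of the methoxy group and is opposed by the pivaloyloxymethyl group on the other flank, next to which the nucleophile must add. Three components must react in order, against protonation of the aryl–copper species and carboxylation of the alkynylcopper itself. A4 needs several steps. In A7 the bond from C2 to ring C is still missing and would have to be made by ether cleavage, sulfonylation and a cross-coupling beside the carboxyl group. The pivalate of A7 is not inert to an aryllithium, and the anisole-type ethers of A7 would need harsh cleavage at the end.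
- Structure and mechanism: A7 and 3 both use an ortho oxygen on ring A as a handle and a carboxyl carbon as the future methylidene carbon; on that design point the two plans are equal. The alternative is an anionic cascade on a strained intermediate, less forgiving than a chelation-guided copper arylation in water.
- Step economy: it would probably be longer, because A7 contains neither the biaryl bond nor the lactone that 6 has after step 2.

Alternative 3: Ring A is cut at C1–C2 and C5–C6. The precursor is the dienyl aryl ester 5-methoxy-2-[(1E,3E)-5-[(tert-butyldimethylsilyl)oxy]penta-1,3-dien-1-yl]phenyl 5-(4-methoxyphenyl)penta-2,4-diynoate (A8), and the cycloaddition with dehydrogenation would deliver 3-methoxy-7-[(4-methoxyphenyl)ethynyl]-8-[(tert-butyldimethylsilyloxy)methyl]-6H-benzo[c]chromen-6-one (A9).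
- Forward reaction: heating A8 would bring the triple bond next to the ester carbonyl onto the diene in an intramolecular (4+2) cycloaddition across the ester tether. DDQ in the same flask would dehydrogenate the cyclohexa-1,4-diene to A9, so ring A and a six-membered lactone close together.
- In its favour, and where it is better: A9 is the direct counterpart of 12. Ring A, the lactone, the biaryl bond, the alkyne and the protected hydroxymethyl group would all be in place after one step. In convergence and in the number of operations after the key step (two against six) it beats the chosen plan, and it avoids the crowded coupling of step 6.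
- Where it is equal: the tether of A8 fixes the regiochemistry as firmly as the carboxylate does in step 2.
- Against it here: esters prefer the conformer in which diene and dienophile point away from each other, so a high temperature is to be expected, and a conjugated diynoate and a silyloxy diene may polymerise there. The distal triple bond of A8 is a second dienophile, and DDQ is not obviously compatible with the electron-rich diene. A8 must be put together from a labile 5-arylpenta-2,4-diynoic acid and an (E,E)-dienyl phenol, each several steps away, and joined by a delicate acylation. As formulated, A9 carries phenolic methyl ethers on rings C and E.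
- Mechanism: an uncatalysed pericyclic step against a copper-mediated substitution; the thermal step has the weaker driving force before aromatisation.
- Step economy: the total would probably be about equal or slightly longer than eight steps because of the length of the road to A8, with more risk concentrated in one step.

Key step: step 2

Remark on the chemistry: the target is taken to be the open quinone methide as drawn and not its ring-closed 6H-benzo[c]chromene isomer.
Remark on the chemistry: the silyl ethers 11 and 13 are taken as catalogue compounds. Phenolic methyl ethers are avoided on purpose, so that no boron-halide ether cleavage is needed once the alkyne, the benzylic alcohol and the carbinol are present.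

## Route

Step 1
Reactants: 1 (4-bromo-2-methoxyphenyl)methanol
Product: 3 6-bromo-3-(hydroxymethyl)-2-methoxybenzoic acid, via C,O-dilithio species 2 (not isolated)
Conditions: LiN(iPr)2 (2.3 equiv), THF, −78 °C; CO2 (gas), −78 °C → rt; aq. HCl
Reagents that add atoms: carbon dioxide, O=C=O
Why: Directed ortho-lithiation and carboxylation: once the hydroxyl has taken the first equivalent of amide, the ring hydrogen between OMe and Br is the most acidic one, as in the well-known lithiation of 3-bromoanisole between its two substituents. Holding the 2-bromoaryllithium at −78 °C should prevent loss of LiBr to an aryne, CO2 traps it as the carboxylate, and the carbonate formed at the alkoxide oxygen falls apart on acidification.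

Step 2
Reactants: 3 6-bromo-3-(hydroxymethyl)-2-methoxybenzoic acid, 4 resorcinol
Product: 6 3-hydroxy-8-(hydroxymethyl)-7-methoxy-6H-benzo[c]chromen-6-one, via biaryl hydroxy acid 5 (not isolated)
Conditions: 4 (3 equiv), NaOH (4 equiv), H2O, 100 °C, argon; CuSO4·5H2O (15 mol %), 100 °C; then HCl to pH 1, 60 °C
Reagents that add atoms: none
Why: This is the Hurtley reaction, a copper-mediated Ullmann-type C-arylation of an enolate-like carbon nucleophile by a 2-bromobenzoate, followed by lactonisation. CuSO4 brings in divalent copper, which the electron-rich resorcinolate should reduce to the active monovalent copper; the carboxylate of 3 binds it and holds it beside the adjacent C–Br bond, so the bromide is activated although the ring is not electron-poor. Resorcinolate, which behaves as the enolate of a vinylogous 1,3-diketone, should transfer its C4 to the copper-bound aryl (Ar–Cu), and tautomerisation of the resulting cyclohexadienone restores the phenol and gives 5 as its carboxylate. On acidification the C2' hydroxyl attacks the carboxyl carbon on C1 and water is lost, a 6-exo-trig acyl substitution that closes the lactone ring of 6 and is favoured because the biaryl bond holds the two groups side by side. No stereocentre is formed. C- over O-arylation is expected from the soft aryl–copper partner and the water-solvated phenoxide oxygens. C4 of 4 is preferred over C2 because it is ortho to one hydroxyl, para to the other and unhindered, whereas C2 lies between both hydroxyls. The excess of 4 should suppress a second arylation of the product phenol, only one C–halogen bond is present, and the methoxy and hydroxymethyl groups are spectators in aqueous base.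

Step 3
Reactants: 6 3-hydroxy-8-(hydroxymethyl)-7-methoxy-6H-benzo[c]chromen-6-one
Product: 7 7-methoxy-3-[(triisopropylsilyl)oxy]-8-{[(triisopropylsilyl)oxy]methyl}-6H-benzo[c]chromen-6-one
Conditions: TIPSCl (2.5 equiv), imidazole, DMF, rt
Reagents that add atoms: triisopropylsilyl chloride, CC(C)[Si](Cl)(C(C)C)C(C)C
Why: Silyl ether formation at the phenol and the primary benzylic alcohol under imidazole catalysis. The bulky triisopropylsilyl group is chosen because it should withstand the Lewis acid, the amine base and the aryllithium of the following steps and still leave with fluoride at the end.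

Step 4
Reactants: 7 7-methoxy-3-[(triisopropylsilyl)oxy]-8-{[(triisopropylsilyl)oxy]methyl}-6H-benzo[c]chromen-6-one
Product: 9 7-hydroxy-3-[(triisopropylsilyl)oxy]-8-{[(triisopropylsilyl)oxy]methyl}-6H-benzo[c]chromen-6-one, via aryloxydichloroborane 8 (not isolated)
Conditions: BCl3 (1.3 equiv), CH2Cl2, −78 → 0 °C; then H2O, 0 °C
Reagents that add atoms: none
Why: Chelation-controlled Lewis acid cleavage of an aryl methyl ether: BCl3 binds between the lactone carbonyl oxygen and the peri methoxy oxygen, chloride removes the methyl group by SN2 attack, and the chelated borane 8 is hydrolysed on work-up. The weakly basic, hindered silyl ether oxygens should not compete at low temperature with a near-stoichiometric amount of reagent.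

Step 5
Reactants: 9 7-hydroxy-3-[(triisopropylsilyl)oxy]-8-{[(triisopropylsilyl)oxy]methyl}-6H-benzo[c]chromen-6-one
Product: 10 6-oxo-3-[(triisopropylsilyl)oxy]-8-{[(triisopropylsilyl)oxy]methyl}-6H-benzo[c]chromen-7-yl trifluoromethanesulfonate
Conditions: Tf2O (1.5 equiv), pyridine, CH2Cl2, 0 °C → rt
Reagents that add atoms: trifluoromethanesulfonic anhydride, O=S(=O)(OS(=O)(=O)C(F)(F)F)C(F)(F)F
Why: O-Sulfonylation of a phenol; the hydrogen-bonded peri hydroxyl is a poor nucleophile but should still be taken by the strongly electrophilic anhydride in pyridine, as is usual for chelated ortho-acyl phenols.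

Step 6
Reactants: 10 6-oxo-3-[(triisopropylsilyl)oxy]-8-{[(triisopropylsilyl)oxy]methyl}-6H-benzo[c]chromen-7-yl trifluoromethanesulfonate, 11 tert-butyl(4-ethynylphenoxy)dimethylsilane
Product: 12 7-({4-[(tert-butyldimethylsilyl)oxy]phenyl}ethynyl)-3-[(triisopropylsilyl)oxy]-8-{[(triisopropylsilyl)oxy]methyl}-6H-benzo[c]chromen-6-one
Conditions: 11 (1.5 equiv), PdCl2(PPh3)2 (5 mol %), CuI (10 mol %), Et3N, DMF, 65 °C, argon
Reagents that add atoms: none
Why: Sonogashira coupling: zerovalent palladium formed in situ from PdCl2(PPh3)2 should insert into the C–OTf bond, which the ortho lactone carbonyl activates. The alkyne is delivered as its CuI-derived acetylide (ArC≡CCu), and reductive elimination forms the C6–C(sp) bond. The anhydrous tertiary amine should leave the aryl silyl ethers intact.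

Step 7
Reactants: 12 7-({4-[(tert-butyldimethylsilyl)oxy]phenyl}ethynyl)-3-[(triisopropylsilyl)oxy]-8-{[(triisopropylsilyl)oxy]methyl}-6H-benzo[c]chromen-6-one, 13 (4-bromophenoxy)(tert-butyl)dimethylsilane
Product: 16 2-[2-{bis[4-(tert-butyldimethylsilyloxy)phenyl](hydroxy)methyl}-3-{[4-(tert-butyldimethylsilyloxy)phenyl]ethynyl}-4-{[(triisopropylsilyl)oxy]methyl}phenyl]-5-[(triisopropylsilyl)oxy]phenol, via aryllithium 14 (not isolated), via ring-opened ketone phenoxide 15 (not isolated)
Conditions: 13 (5 equiv), n-BuLi (4.8 equiv), THF, −78 °C; then 12, −78 → 0 °C; aq. NH4Cl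
Reagents that add atoms: none
Why: Double addition of an aryllithium to a lactone (ester to tertiary alcohol): 14, made by bromine–lithium exchange from 13, adds to the lactone carbonyl of 12. The tetrahedral adduct expels the ring C phenoxide to give ketone 15, which takes up a second 14. Rings B and D are identical at this stage, so the two additions need no differentiation, and the phenoxide, the alkyne and the bulky silyl ethers should be inert to the aryllithium at low temperature.

Step 8
Reactants: 16 2-[2-{bis[4-(tert-butyldimethylsilyloxy)phenyl](hydroxy)methyl}-3-{[4-(tert-butyldimethylsilyloxy)phenyl]ethynyl}-4-{[(triisopropylsilyl)oxy]methyl}phenyl]-5-[(triisopropylsilyl)oxy]phenol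
Product: 18 Selaginellin F, via desilylated triarylcarbinol 17 (not isolated)
Conditions: TBAF (7 equiv), THF, 0 °C → rt, argon; then AcOH (excess), rt
Reagents that add atoms: none
Why: Fluoride-induced desilylation, driven by Si–F bond formation, should free all five oxygens and give 17. Under the mild acid the bis(4-hydroxyphenyl)carbinol ionises to a triarylmethyl cation stabilised by two para oxygens and loses a phenolic proton, the classical fuchsone (quinone methide) formation. Ring B is symmetric, so no double-bond isomer can arise, and the short, cold, weakly acidic treatment is meant to spare the alkyne and to disfavour closure by the C2' hydroxyl of ring C.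

## Compound list

1 | (4-bromo-2-methoxyphenyl)methanol | COc1cc(Br)ccc1CO | starting material
2 | lithium (4-bromo-3-lithio-2-methoxyphenyl)methanolate (C,O-dilithio species) | [Li]OCc1ccc(Br)c([Li])c1OC | intermediate (not isolated)
3 | 6-bromo-3-(hydroxymethyl)-2-methoxybenzoic acid | OC(=O)c1c(Br)ccc(CO)c1OC | intermediate
4 | resorcinol (benzene-1,3-diol) | Oc1cccc(O)c1 | starting material
5 | 2',4'-dihydroxy-4-(hydroxymethyl)-3-methoxy-[1,1'-biphenyl]-2-carboxylic acid | OC(=O)c1c(-c2ccc(O)cc2O)ccc(CO)c1OC | intermediate (not isolated)
6 | 3-hydroxy-8-(hydroxymethyl)-7-methoxy-6H-benzo[c]chromen-6-one | O=C1Oc2cc(O)ccc2-c2ccc(CO)c(OC)c12 | intermediate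
7 | 7-methoxy-3-[(triisopropylsilyl)oxy]-8-{[(triisopropylsilyl)oxy]methyl}-6H-benzo[c]chromen-6-one | O=C1Oc2cc(O[Si](C(C)C)(C(C)C)C(C)C)ccc2-c2ccc(CO[Si](C(C)C)(C(C)C)C(C)C)c(OC)c12 | intermediate
8 | 7-[(dichloroboranyl)oxy]-3-[(triisopropylsilyl)oxy]-8-{[(triisopropylsilyl)oxy]methyl}-6H-benzo[c]chromen-6-one | O=C1Oc2cc(O[Si](C(C)C)(C(C)C)C(C)C)ccc2-c2ccc(CO[Si](C(C)C)(C(C)C)C(C)C)c(OB(Cl)Cl)c12 | intermediate (not isolated)
9 | 7-hydroxy-3-[(triisopropylsilyl)oxy]-8-{[(triisopropylsilyl)oxy]methyl}-6H-benzo[c]chromen-6-one | O=C1Oc2cc(O[Si](C(C)C)(C(C)C)C(C)C)ccc2-c2ccc(CO[Si](C(C)C)(C(C)C)C(C)C)c(O)c12 | intermediate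
10 | 6-oxo-3-[(triisopropylsilyl)oxy]-8-{[(triisopropylsilyl)oxy]methyl}-6H-benzo[c]chromen-7-yl trifluoromethanesulfonate | O=C1Oc2cc(O[Si](C(C)C)(C(C)C)C(C)C)ccc2-c2ccc(CO[Si](C(C)C)(C(C)C)C(C)C)c(OS(=O)(=O)C(F)(F)F)c12 | intermediate
11 | tert-butyl(4-ethynylphenoxy)dimethylsilane | C#Cc1ccc(O[Si](C)(C)C(C)(C)C)cc1 | starting material
12 | 7-({4-[(tert-butyldimethylsilyl)oxy]phenyl}ethynyl)-3-[(triisopropylsilyl)oxy]-8-{[(triisopropylsilyl)oxy]methyl}-6H-benzo[c]chromen-6-one | O=C1Oc2cc(O[Si](C(C)C)(C(C)C)C(C)C)ccc2-c2ccc(CO[Si](C(C)C)(C(C)C)C(C)C)c(C#Cc3ccc(O[Si](C)(C)C(C)(C)C)cc3)c12 | intermediate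
13 | (4-bromophenoxy)(tert-butyl)dimethylsilane | Brc1ccc(O[Si](C)(C)C(C)(C)C)cc1 | starting material
14 | {4-[(tert-butyldimethylsilyl)oxy]phenyl}lithium | [Li]c1ccc(O[Si](C)(C)C(C)(C)C)cc1 | intermediate (not isolated)
15 | lithium 2-[2-{4-[(tert-butyldimethylsilyl)oxy]benzoyl}-3-({4-[(tert-butyldimethylsilyl)oxy]phenyl}ethynyl)-4-{[(triisopropylsilyl)oxy]methyl}phenyl]-5-[(triisopropylsilyl)oxy]phenolate | [Li]Oc1cc(O[Si](C(C)C)(C(C)C)C(C)C)ccc1-c1ccc(CO[Si](C(C)C)(C(C)C)C(C)C)c(C#Cc2ccc(O[Si](C)(C)C(C)(C)C)cc2)c1C(=O)c1ccc(O[Si](C)(C)C(C)(C)C)cc1 | intermediate (not isolated)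
16 | 2-[2-{bis[4-(tert-butyldimethylsilyloxy)phenyl](hydroxy)methyl}-3-{[4-(tert-butyldimethylsilyloxy)phenyl]ethynyl}-4-{[(triisopropylsilyl)oxy]methyl}phenyl]-5-[(triisopropylsilyl)oxy]phenol | OC(c1ccc(O[Si](C)(C)C(C)(C)C)cc1)(c1ccc(O[Si](C)(C)C(C)(C)C)cc1)c1c(-c2ccc(O[Si](C(C)C)(C(C)C)C(C)C)cc2O)ccc(CO[Si](C(C)C)(C(C)C)C(C)C)c1C#Cc1ccc(O[Si](C)(C)C(C)(C)C)cc1 | intermediate
17 | 4-[2-[bis(4-hydroxyphenyl)(hydroxy)methyl]-4-(hydroxymethyl)-3-[(4-hydroxyphenyl)ethynyl]phenyl]benzene-1,3-diol | OC(c1ccc(O)cc1)(c1ccc(O)cc1)c1c(-c2ccc(O)cc2O)ccc(CO)c1C#Cc1ccc(O)cc1 | intermediate (not isolated)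
18 | Selaginellin F, 4-{[2',4'-dihydroxy-4-(hydroxymethyl)-3-[(4-hydroxyphenyl)ethynyl]-[1,1'-biphenyl]-2-yl](4-hydroxyphenyl)methylidene}cyclohexa-2,5-dien-1-one | O=C1C=CC(=C(c2ccc(O)cc2)c2c(-c3ccc(O)cc3O)ccc(CO)c2C#Cc2ccc(O)cc2)C=C1 | target

## Step count and least certain steps

Total step count: 8. Longest linear sequence: 8 steps (1 → 3 → 6 → 7 → 9 → 10 → 12 → 16 → 18); 4, 11 and 13 enter as purchased compounds. The least certain steps are the key step (step 2) and steps 1, 4, 6, 7 and 8; of these, steps 7 and 8 are judged the most exposed.

Key step (step 2). The most likely failure is loss of the bromine by reduction or hydroxylation before the carbon nucleophile is transferred. The carboxylate of 3 has a substituent on each flank and is twisted out of the ring plane, so it holds copper less well than a simple 2-bromobenzoate, and in hot aqueous hydroxide the copper-bound aryl can be protonated or take up hydroxide. A second arylation of the product phenol and air oxidation of resorcinolate are lesser concerns. The fallback makes the same bond by a different principle and sets out from 3. Alkylation of the carboxylate (MeI, KHCO3, DMF) would give methyl 6-bromo-3-(hydroxymethyl)-2-methoxybenzoate F1. Suzuki–Miyaura coupling with commercial [2,4-bis(benzyloxy)phenyl]boronic acid (Pd(OAc)2, SPhos, K3PO4, toluene–H2O, 90 °C) would give methyl 2',4'-bis(benzyloxy)-4-(hydroxymethyl)-3-methoxy-[1,1'-biphenyl]-2-carboxylate F2. Hydrogenolysis (H2, Pd/C, EtOAc) and a trace of TsOH would free both phenols and let the C2' hydroxyl close the lactone, coming back at 6.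

At step 1 the second deprotonation may be slow or incomplete, because the alkoxide formed first (ROLi) aggregates with the amide base and lowers its kinetic basicity. Warming to force the lithiation would let the 2-bromoaryllithium lose LiBr to an aryne. The fallback sets out from 1 and removes the alkoxide. Silylation (TBSCl, imidazole, DMF) would give tert-butyl[(4-bromo-2-methoxybenzyl)oxy]dimethylsilane F3. Lithiation with LiN(iPr)2 (1.2 equiv, THF, −78 °C) on this neutral substrate and a CO2 quench would give 6-bromo-3-{[(tert-butyldimethylsilyl)oxy]methyl}-2-methoxybenzoic acid F4. Aqueous HCl in THF would remove the silyl group and come back at 3.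

At step 4 the risk is attack of the boron Lewis acid on the benzylic silyl ether beside the methoxy group, with loss of that protecting group or its replacement by chloride, once the reagent is no longer held by the carbonyl chelate. The fallback inverts the order of protection and ether cleavage and sets out from 6. BCl3 (3.5 equiv, CH2Cl2, −78 → 0 °C) on the unprotected compound should only tie the hydroxyls up as borates while the chelated methyl ether is cleaved, and hydrolysis would give 3,7-dihydroxy-8-(hydroxymethyl)-6H-benzo[c]chromen-6-one F5. TIPSCl (2.2 equiv) and imidazole should then silylate the C3 phenol and the primary alcohol but not the hydrogen-bonded, flanked C7 hydroxyl, coming back at 9.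

At step 6 transmetalation and reductive elimination may be slow at a carbon flanked by the lactone carbonyl and the silyloxymethyl group. S–O cleavage of the sulfonate by the amine and copper-mediated oxidative dimerisation of 11 could then take over. The fallback is a copper-free and amine-free Stille coupling and sets out from 10 and 11. Deprotonation of 11 (n-BuLi, THF, −78 °C) and quenching with Bu3SnCl would give tributyl({4-[(tert-butyldimethylsilyl)oxy]phenyl}ethynyl)stannane F6. With 10 (Pd(PPh3)4, LiCl, dioxane, 90 °C) this should come back at 12.

At step 7 the second addition may stall. After the first addition the anionic intermediate 15 can re-close to a cyclic hemiketal alkoxide, and its ketone is shielded by the twisted ring C and the alkyne. Warming to force the addition invites 5-exo attack of the tertiary alkoxide on the neighbouring triple bond. The fallback separates the two additions and sets out from 12. Treatment with 14 (1.2 equiv, −78 °C, cold quench) would give {4-[(tert-butyldimethylsilyl)oxy]phenyl}[3-({4-[(tert-butyldimethylsilyl)oxy]phenyl}ethynyl)-2'-hydroxy-4'-[(triisopropylsilyl)oxy]-4-{[(triisopropylsilyl)oxy]methyl}-[1,1'-biphenyl]-2-yl]methanone F7. TBSCl and imidazole would then cap the phenol and lock the open ketone as {4-[(tert-butyldimethylsilyl)oxy]phenyl}[2'-[(tert-butyldimethylsilyl)oxy]-3-({4-[(tert-butyldimethylsilyl)oxy]phenyl}ethynyl)-4'-[(triisopropylsilyl)oxy]-4-{[(triisopropylsilyl)oxy]methyl}-[1,1'-biphenyl]-2-yl]methanone F8. Next, 14 premixed with anhydrous CeCl3 (to give ArCeCl2) would add to the now neutral ketone and give bis{4-[(tert-butyldimethylsilyl)oxy]phenyl}[2'-[(tert-butyldimethylsilyl)oxy]-3-({4-[(tert-butyldimethylsilyl)oxy]phenyl}ethynyl)-4'-[(triisopropylsilyl)oxy]-4-{[(triisopropylsilyl)oxy]methyl}-[1,1'-biphenyl]-2-yl]methanol F9. Under the conditions of step 8 this compound would come back at 18 (through 17).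

At step 8 the most likely failure is ring-chain isomerisation. The C2' hydroxyl of ring C may capture the triarylmethyl cation, or add to the quinone methide, and close a six-membered cyclic ether. Prolonged contact with fluoride could also add the benzylic alkoxide across the alkyne. The fallback sets out from 16 and accepts the closed isomer as an intermediate. Desilylation and a longer acid treatment would lead to 6,6-bis(4-hydroxyphenyl)-8-(hydroxymethyl)-7-[(4-hydroxyphenyl)ethynyl]-6H-benzo[c]chromen-3-ol F10. Brief treatment with dilute NaOH in MeOH–H2O at 0 °C under argon should let a para phenoxide expel the ring C aryloxide and open the ring to the delocalised quinone methide phenolate. Pouring into cold NaH2PO4 buffer (about pH 6) and immediate extraction would come back at 18.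

## Further compounds

F1 | step 2 | methyl 6-bromo-3-(hydroxymethyl)-2-methoxybenzoate | COC(=O)c1c(Br)ccc(CO)c1OC
F2 | step 2 | methyl 2',4'-bis(benzyloxy)-4-(hydroxymethyl)-3-methoxy-[1,1'-biphenyl]-2-carboxylate | COC(=O)c1c(-c2ccc(OCc3ccccc3)cc2OCc2ccccc2)ccc(CO)c1OC
F3 | step 1 | tert-butyl[(4-bromo-2-methoxybenzyl)oxy]dimethylsilane | COc1cc(Br)ccc1CO[Si](C)(C)C(C)(C)C
F4 | step 1 | 6-bromo-3-{[(tert-butyldimethylsilyl)oxy]methyl}-2-methoxybenzoic acid | OC(=O)c1c(Br)ccc(CO[Si](C)(C)C(C)(C)C)c1OC
F5 | step 4 | 3,7-dihydroxy-8-(hydroxymethyl)-6H-benzo[c]chromen-6-one | O=C1Oc2cc(O)ccc2-c2ccc(CO)c(O)c12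
F6 | step 6 | tributyl({4-[(tert-butyldimethylsilyl)oxy]phenyl}ethynyl)stannane | CCCC[Sn](CCCC)(CCCC)C#Cc1ccc(O[Si](C)(C)C(C)(C)C)cc1
F7 | step 7 | {4-[(tert-butyldimethylsilyl)oxy]phenyl}[3-({4-[(tert-butyldimethylsilyl)oxy]phenyl}ethynyl)-2'-hydroxy-4'-[(triisopropylsilyl)oxy]-4-{[(triisopropylsilyl)oxy]methyl}-[1,1'-biphenyl]-2-yl]methanone | Oc1cc(O[Si](C(C)C)(C(C)C)C(C)C)ccc1-c1ccc(CO[Si](C(C)C)(C(C)C)C(C)C)c(C#Cc2ccc(O[Si](C)(C)C(C)(C)C)cc2)c1C(=O)c1ccc(O[Si](C)(C)C(C)(C)C)cc1
F8 | step 7 | {4-[(tert-butyldimethylsilyl)oxy]phenyl}[2'-[(tert-butyldimethylsilyl)oxy]-3-({4-[(tert-butyldimethylsilyl)oxy]phenyl}ethynyl)-4'-[(triisopropylsilyl)oxy]-4-{[(triisopropylsilyl)oxy]methyl}-[1,1'-biphenyl]-2-yl]methanone | CC(C)(C)[Si](C)(C)Oc1cc(O[Si](C(C)C)(C(C)C)C(C)C)ccc1-c1ccc(CO[Si](C(C)C)(C(C)C)C(C)C)c(C#Cc2ccc(O[Si](C)(C)C(C)(C)C)cc2)c1C(=O)c1ccc(O[Si](C)(C)C(C)(C)C)cc1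
F9 | step 7 | bis{4-[(tert-butyldimethylsilyl)oxy]phenyl}[2'-[(tert-butyldimethylsilyl)oxy]-3-({4-[(tert-butyldimethylsilyl)oxy]phenyl}ethynyl)-4'-[(triisopropylsilyl)oxy]-4-{[(triisopropylsilyl)oxy]methyl}-[1,1'-biphenyl]-2-yl]methanol | OC(c1ccc(O[Si](C)(C)C(C)(C)C)cc1)(c1ccc(O[Si](C)(C)C(C)(C)C)cc1)c1c(-c2ccc(O[Si](C(C)C)(C(C)C)C(C)C)cc2O[Si](C)(C)C(C)(C)C)ccc(CO[Si](C(C)C)(C(C)C)C(C)C)c1C#Cc1ccc(O[Si](C)(C)C(C)(C)C)cc1
F10 | step 8 | 6,6-bis(4-hydroxyphenyl)-8-(hydroxymethyl)-7-[(4-hydroxyphenyl)ethynyl]-6H-benzo[c]chromen-3-ol | Oc1ccc(cc1)C1(c2ccc(O)cc2)Oc2cc(O)ccc2-c2ccc(CO)c(C#Cc3ccc(O)cc3)c12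
A1 | alternative 1 | 4-[(tert-butyldimethylsilyl)oxy]but-2-yn-1-yl 3-(2,4-dimethoxyphenyl)prop-2-ynoate | COc1ccc(C#CC(=O)OCC#CCO[Si](C)(C)C(C)(C)C)c(OC)c1
A2 | alternative 1 | acetylene | C#C
A3 | alternative 1 | 7-(2,4-dimethoxyphenyl)-4-[(tert-butyldimethylsilyloxy)methyl]isobenzofuran-1(3H)-one | COc1ccc(-c2ccc(CO[Si](C)(C)C(C)(C)C)c3c2C(=O)OC3)c(OC)c1
A4 | alternative 2 | 3-methoxy-6-[(pivaloyloxy)methyl]-2-(trimethylsilyl)phenyl trifluoromethanesulfonate | COc1ccc(COC(=O)C(C)(C)C)c(OS(=O)(=O)C(F)(F)F)c1[Si](C)(C)C
A5 | alternative 2 | 4-ethynylanisole | C#Cc1ccc(OC)cc1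
A6 | alternative 2 | carbon dioxide | O=C=O
A7 | alternative 2 | 6-methoxy-2-[(4-methoxyphenyl)ethynyl]-3-(pivaloyloxymethyl)benzoic acid | CC(C)(C)C(=O)OCc1ccc(OC)c(C(=O)O)c1C#Cc1ccc(OC)cc1
A8 | alternative 3 | 5-methoxy-2-[(1E,3E)-5-[(tert-butyldimethylsilyl)oxy]penta-1,3-dien-1-yl]phenyl 5-(4-methoxyphenyl)penta-2,4-diynoate | COc1ccc(/C=C/C=C/CO[Si](C)(C)C(C)(C)C)c(OC(=O)C#CC#Cc2ccc(OC)cc2)c1
A9 | alternative 3 | 3-methoxy-7-[(4-methoxyphenyl)ethynyl]-8-[(tert-butyldimethylsilyloxy)methyl]-6H-benzo[c]chromen-6-one | COc1ccc2c(c1)OC(=O)c1c-2ccc(CO[Si](C)(C)C(C)(C)C)c1C#Cc1ccc(OC)cc1
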